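Which vessel should take this charge depends on one dispute: does the reagent last long enough to count as an excess?

| flask | substrate | reagent | scavenger | time | remark |
|---|---|---|---|---|---|
| south-west | 0.40 M | 1.00 M | 0.400 M | 80 min | a closed flask charged with all of it at once and left for 80 min |
| north | 0.40 M (fed, over 64.0 min) | 1.00 M | 0.400 M | 80 min | all but substrate at the start; substrate goes in evenly over 64.0 min, the run ends at 80 min |
| north-east | 0.40 M | 1.00 M | 0.400 M |  | one stirred flow tank at steady state, fed with the mixture as stated, mean residence time 400 min |
| east | 0.40 M | 1.00 M | 0.400 M |  | one stirred flow tank at steady state, fed with the mixture as stated, mean residence time 80 min |

    intermediate → target (k1 = 2.43 × 10⁻⁴ /s)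
    reagent + released group ⇌ idle adduct, settled at all times (K2 = 0.325 /M)
    substrate + reagent → intermediate + released group (k3 = 0.00219 /M/s)
    2 reagent → homo dimer (k4 = 0.00758 /M/s)
    scavenger + released group → scavenged by-product (k5 = 0.138 /M/s)

- released group is meant together with its idle adduct
- a doubled species enters its step squared and goes two at a time
- the stated concentrations are those of everything mixed, before any reaction; amounts are the same in each set-up
- the feed brings no volume worth counting
- run time (south-west): 80 min

* the set-up with the highest amount of intermediate at the outlet or at the end, in percent of the substrate put in ("none" if the first two lie within 2 percentage points) (south-west / north / north-east / east / none)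
* amount of intermediate at the outlet or at the end, in percent of the substrate put in, south-west
* amount of intermediate at the outlet or at the end, in percent of the substrate put in, north
* amount of intermediate at the outlet or at the end, in percent of the substrate put in, north-east
* amount of intermediate at the outlet or at the end, in percent of the substrate put in, east

One chemist says it does. The reagent is charged at 2.50 times the substrate, so the substrate should fall pseudo-first-order, with a half-life of 5.3 min. South-west then makes its intermediate early and ends with 35.0 % after decay.

The other chemist says it does not. The first half-life of the reagent by the dimer step is 1.10 min, shorter than the substrate's, so the reagent falls before the substrate has turned over.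

My own reckoning follows the second view and writes the reagent balance. Let R and A be the reagent and substrate concentrations, a twice the dimer constant, b the constant of the substrate step, and θ the running time integral of R, the exposure. Then A falls as exp(−bθ), and R falls per unit of exposure at the rate aR + bA. This equation is linear in θ. Setting R to zero gives the logarithm of one plus (a − b)R/(bA), with R and A as charged, divided by a − b. That is 213 M·s, the exposure ceiling, the exposure at which R reaches zero in this balance for the south-west charge. On this reckoning south-west keeps 62.7 % of its substrate. If the converted part were all made at the start and then decayed for the whole run, 11.6 % would stand as intermediate at the end.

The forecast takes the second side, with the words “The reagent dimerises quickly”. It names east as best, with 13.5 % for south-west, 4.9 % for north, 10.2 % for north-east and 23.4 % for east. My south-west figure is lower than its 13.5 %, since I dated the conversion at the very start.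

The simulation gives east as best, with 13.5 %, 4.86 %, 10.2 % and 23.4 % in the order of the forecast. The first chemist's 35.0 % for south-west is higher than the simulated 13.5 %; that picture fits south-west over times short against 1.10 min, while the reagent stands near its charge.

At 0.862 min in south-west the reagent goes to homo dimer 10 times as fast as into the substrate step. At 80.0 min south-west holds 63 % of its substrate, against 62.7 % from the exposure ceiling. In east the exposure is the steady reagent level 0.0980 M times the mean residence time, 470 M·s; the converted share bθ/(one plus bθ), divided by one plus the decay constant of the intermediate times that residence time, comes to 23.4 % of the substrate as intermediate.

The numbers are invented; the run is a simulation.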